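In moles per litre, we want how much product stands in each flask at the end, and we reckon it on paper first.

in all of them: free base 0.0750 M; time 2.5 d
- south-east: electrophile 0.25 M; nucleophile 0.375 M (fed, over 50 h); the addition at 40 °C, then warmed to 80 °C; the feed brings no volume worth counting
- south: electrophile 0.25 M; nucleophile 0.375 M (fed, over 12 h); all else is in the flask from the start; the feed brings no volume worth counting; temperature 80 °C
- east: electrophile 0.25 M (in portions, 3, over 50 h); nucleophile 0.375 M; first portion at the start, last at 50 h; temperature 80 °C
- north-west: electrophile 0.25 M (fed, over 50 h); nucleophile 0.375 M; all else is in the flask from the start; the feed brings no volume worth counting; temperature 80 °C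
- south-west: electrophile 0.25 M; nucleophile 0.375 M (fed, over 50 h); all else is in the flask from the start; the feed brings no volume worth counting; temperature 80 °C

    nucleophile + acid set free ⇌ protonated nucleophile, settled at all times (K1 = 100 L mol⁻¹, ΔH1 = −90.0 kJ mol⁻¹)
    crystals ⇌ acid set free, rate k2*(cs2 - [acid set free]) while solid is left; crystals form when [acid set free] > cs2 (cs2 = 0.091 M, k2 = 0.0035 min⁻¹)
    electrophile + nucleophile ⇌ acid set free + product (K3 = 0.71, k3 = 5.0 × 10⁻⁴ L mol⁻¹ min⁻¹, Ea3 = 86.0 kJ mol⁻¹, ΔH3 = −73.0 kJ mol⁻¹)
    acid set free + free base ⇌ salt of the base (K4 = 1400 L mol⁻¹, k4 = 0.0095 L mol⁻¹ min⁻¹, Ea4 = 84.0 kJ mol⁻¹, ΔH4 = −60.0 kJ mol⁻¹)
    (constants at 80 °C)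

- the flask with the highest amount of product, in percent of the electrophile charged ("all alike" if they lie within 1.5 percentage points) (south-east / south / east / north-west / south-west / all alike)
- final product, as a percentage of the electrophile charged, in south-east
- final product, as a percentage of the electrophile charged, in south
- final product, as a percentage of the electrophile charged, in east
- final product, as a percentage of the electrophile charged, in north-west
- final product, as a percentage of the electrophile charged, in south-west

- for acid set free the crystals are counted in
- as a solid, counted per litre of solution: crystals
- all constants are for 80 °C and move with temperature by the activation energies and enthalpies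

**First instants.** We follow south. The nucleophile comes in over 12 h, and the step to product is the rate-limiting step: against the whole charge of nucleophile an electrophile has a mean life of 88.9 h, longer than the 60 h of the run. Protonation is kept at balance, and with the full charge in, protonated nucleophile stands to acid set free as 37.5 to one, so nearly all of that acid sits on a nucleophile. We therefore take each product to cost two nucleophile, one reacting and one protonated.

**The middle.** On that count, electrophile left is its charge less the product, and free nucleophile is its charge less two products. Leaving out the back step and dividing their rates of loss, the natural logarithm of the ratio of electrophile to free nucleophile climbs steadily. This climb per hour we call the drift, the rate constant times two electrophile charges less one nucleophile charge: 0.00375 h⁻¹. A steady feed has its mean arrival at half the feed time, so we count the full-charge time as the reading time less that. In south this is 54.0 h, and the ratio rises from 0.667 to 0.816. That means 0.0887 M of product, 35.5% of the charge.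

**The end.** By this reckoning south has made 0.0887 M of acid, less than the solubility of 0.091 M even if none were bound, so we expect no crystals. The reckoning puts free nucleophile in south at 0.198 M and free acid near 0.00449 M. The rate of the free base on that acid then comes to 20.1% of the product rate in south, less than that rate.

**Other flasks.** South-west, north-west and east receive their reagent on average at 25.0 h, east in its 3 portions, so each has 35.0 h of full-charge time. The drift then gives 0.0674 M, or 27.0%. South-east we count from the end of its feed at 40 °C, leaving the cold hours out: 10.0 h gives 0.0249 M, or 9.94%.

**The forecast.** It names south, with 35.5% there, 26.4% in south-west, 26.2% in north-west, 25.9% in east and 10.6% in south-east. Its ground: “Each acid formed removes a second nucleophile”. It stands lower than our figure for south-west and higher than ours for south-east.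

**The readings.** The most product stands in south, 35.7%, against 26.3% in south-west, 26.5% in north-west, 25.9% in east and 10.5% in south-east. Our south-west figure lies 0.61 percentage points above its reading. Read backwards through the drift, the product of south asks for 54.5 h of full-charge time, beside our 54.0 h. The neighbouring flask is south stopped at 15 h: its full-charge time is 9.00 h, the drift lifts the ratio to 0.690, and the reckoning gives 9.05%. That flask reads 8.99%.

(The constants are invented.)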